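## Retrosynthetic overview

1. Cembrane numbering is used: C1/C2 are the lactone CH and CH–O, C3=C4 is E, C7=C8 is Z, C11/C12 carry the epoxide, C13 is CH–OAc, C14 is CH2, and C15–C17 are the acrylate α‑carbon, carbonyl and methylene.
2. The C1–C2 bond is made last: a chiral‑phosphoric‑acid‑catalysed intramolecular allylboration of the C2 enal by a 2‑(methoxycarbonyl)allylboronate closes the 14‑membered ring and the lactone in one operation.
3. Before that, C1=C15 comes from cross‑metathesis, and C13–C14 from catalyst‑controlled allylboration of a C13 epoxy aldehyde (sets C13).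
4. The epoxide is the first ring: organocatalytic iminium epoxidation of the C13 α‑branched enal sets C11 and C12, the first stereocentres.
5. The chain comes from nerylacetone by a two‑carbon Horner–Wadsworth–Emmons extension and allylic oxidation of the terminal (E)‑methyl group.

Assumption: nerylacetone is bought as the pure (5Z) isomer; the catalyst antipodes in steps 3, 4 and 9 are assigned by analogy with simple substrates and would be confirmed on the first run (for step 3 the pseudo‑enantiomeric pair 9‑amino(9‑deoxy)epiquinidine/(S)‑TRIP is used if the antipode forms).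

## Route

Step 1
Reactants: 1 nerylacetone, (5Z)-6,10-dimethylundeca-5,9-dien-2-one; 2 diethyl {2-[methoxy(methyl)amino]-2-oxoethyl}phosphonate
Product: 3 (2E,6Z)-N-methoxy-N,3,7,11-tetramethyldodeca-2,6,10-trienamide
Conditions: NaH (1.3 equiv), THF, 0 °C → 60 °C, 16 h; chromatography removes the minor (2Z) isomer
Reagents that add atoms: none
Why: Horner–Wadsworth–Emmons olefination of the methyl ketone gives mainly the (2E) unsaturated Weinreb amide, which masks the later C2 aldehyde through the oxidation, epoxidation and allylation steps.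

Step 2
Reactants: 3 (2E,6Z)-N-methoxy-N,3,7,11-tetramethyldodeca-2,6,10-trienamide
Product: 5 (2E,6Z,10E)-N-methoxy-N,3,7,11-tetramethyl-12-oxododeca-2,6,10-trienamide, via allylic alcohol 4 (not isolated)
Conditions: SeO2 (0.3 equiv), salicylic acid (0.1 equiv), t-BuOOH (70 % aq., 3 equiv), CH2Cl2, 0 °C → rt, 24 h; filter; then MnO2 (15 equiv), CH2Cl2, rt
Reagents that add atoms: selenium dioxide, O=[Se]=O (catalytic oxygen carrier); tert-butyl hydroperoxide, CC(C)(C)OO (terminal oxygen source)
Why: SeO2 allylic oxidation (ene reaction, then [2,3]-shift) goes to the (E)-methyl of the most accessible, non-conjugated terminal alkene, and MnO2 then converges the alcohol/aldehyde mixture to the (10E)-enal.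

Step 3
Reactants: 5 (2E,6Z,10E)-N-methoxy-N,3,7,11-tetramethyl-12-oxododeca-2,6,10-trienamide
Product: 6 (2E,6Z)-9-[(2S,3R)-3-formyl-3-methyloxiran-2-yl]-N-methoxy-N,3,7-trimethylnona-2,6-dienamide
Conditions: 9-amino(9-deoxy)epiquinine (10 mol %), (R)-TRIP [3,3′-bis(2,4,6-triisopropylphenyl)-1,1′-binaphthyl-2,2′-diyl hydrogen phosphate] (20 mol %), 50 % aq. H2O2 (3 equiv), THF, 50 °C, 24 h
Reagents that add atoms: hydrogen peroxide, OO
Why: Iminium-catalysed nucleophilic epoxidation of an α-branched enal: only the aldehyde forms an iminium ion with the primary amine, H2O2 adds at the β-carbon inside the chiral ion pair and the enamine closes the trans epoxide, setting the two epoxide centres (the first stereocentres) while the amide-conjugated and isolated alkenes are untouched.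

Step 4
Reactants: 6 (2E,6Z)-9-[(2S,3R)-3-formyl-3-methyloxiran-2-yl]-N-methoxy-N,3,7-trimethylnona-2,6-dienamide; 7 allylboronic acid pinacol ester
Product: 9 (2E,6Z)-9-[(2S,3S)-3-[(1R)-1-hydroxybut-3-en-1-yl]-3-methyloxiran-2-yl]-N-methoxy-N,3,7-trimethylnona-2,6-dienamide, via pinacol borate 8 (not isolated)
Conditions: (R)-TRIP (5 mol %), toluene, −30 °C, 24 h; then aq. NaHCO3
Reagents that add atoms: none
Why: Chiral phosphoric acid-catalysed allylboration through a closed chair transition state; the catalyst, not the weak Felkin bias of the epoxy aldehyde, fixes the aldehyde face and gives the (R) carbinol (threo to the epoxide), by analogy with the (R)-alcohols that (R)-TRIP gives from simple aldehydes.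

Step 5
Reactants: 9 (2E,6Z)-9-[(2S,3S)-3-[(1R)-1-hydroxybut-3-en-1-yl]-3-methyloxiran-2-yl]-N-methoxy-N,3,7-trimethylnona-2,6-dienamide
Product: 11 (2E,6Z)-9-[(2S,3S)-3-[(1R)-1-hydroxybut-3-en-1-yl]-3-methyloxiran-2-yl]-3,7-dimethylnona-2,6-dienal, via aluminium hemiaminal 10 (not isolated)
Conditions: iBu2AlH (2.5 equiv), THF, −78 °C, 1 h; then aq. KNaC4H4O6 (potassium sodium tartrate)
Reagents that add atoms: none
Why: Weinreb amide reduction stops at the N,O-chelated aluminium hemiaminal, which gives the enal only on work-up; at −78 °C the epoxide is not opened and no stereocentre is touched.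

Step 6
Reactants: 11 (2E,6Z)-9-[(2S,3S)-3-[(1R)-1-hydroxybut-3-en-1-yl]-3-methyloxiran-2-yl]-3,7-dimethylnona-2,6-dienal
Product: 12 (1R)-1-[(2R,3S)-3-[(3Z,7E)-3,7-dimethyl-9-oxonona-3,7-dien-1-yl]-2-methyloxiran-2-yl]but-3-en-1-yl acetate
Conditions: Ac2O (2 equiv), pyridine, DMAP (10 mol %), CH2Cl2, 0 °C → rt
Reagents that add atoms: acetic anhydride, CC(=O)OC(C)=O
Why: DMAP-catalysed O-acylation of the secondary alcohol with retention at C13 (the oxirane descriptor changes from S to R only because the ligand priorities change).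

Step 7
Reactants: 13 methyl 2-(bromomethyl)acrylate; 14 bis(pinacolato)diboron
Product: 15 methyl 2-[(4,4,5,5-tetramethyl-1,3,2-dioxaborolan-2-yl)methyl]prop-2-enoate
Conditions: CuCl (10 mol %), KOAc (1.5 equiv), DMF, rt, 12 h
Reagents that add atoms: none
Why: Copper-catalysed allylic borylation: the boryl-copper species adds to the acrylate terminus and bromide is eliminated (SN2′), giving the known 2-alkoxycarbonyl allylboronate.

Step 8
Reactants: 12 (1R)-1-[(2R,3S)-3-[(3Z,7E)-3,7-dimethyl-9-oxonona-3,7-dien-1-yl]-2-methyloxiran-2-yl]but-3-en-1-yl acetate; 15 methyl 2-[(4,4,5,5-tetramethyl-1,3,2-dioxaborolan-2-yl)methyl]prop-2-enoate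
Product: 16 methyl (2E,5R)-5-acetoxy-5-[(2R,3S)-3-[(3Z,7E)-3,7-dimethyl-9-oxonona-3,7-dien-1-yl]-2-methyloxiran-2-yl]-2-[(4,4,5,5-tetramethyl-1,3,2-dioxaborolan-2-yl)methyl]pent-2-enoate
Conditions: second-generation Hoveyda–Grubbs catalyst RuCl2(H2IMes)(=CH-C6H4-2-OiPr) (10 mol %), 15 (4 equiv), CH2Cl2, 40 °C, 24 h
Reagents that add atoms: none
Why: Olefin cross-metathesis of the only terminal alkene with an excess of a non-dimerising 1,1-disubstituted acrylate (as with methacrylates) gives the trisubstituted enoate with the chain trans to the ester and cis to CH2B; the trisubstituted alkenes, the enal and the allyl boronate are inert to the carbene.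

Step 9
Reactants: 16 methyl (2E,5R)-5-acetoxy-5-[(2R,3S)-3-[(3Z,7E)-3,7-dimethyl-9-oxonona-3,7-dien-1-yl]-2-methyloxiran-2-yl]-2-[(4,4,5,5-tetramethyl-1,3,2-dioxaborolan-2-yl)methyl]pent-2-enoate
Product: 18 (1S,2S,3E,7Z,11S,12R,13R)-13-acetoxy-11,12-epoxycembra-3,7,15(17)-trien-16,2-olide, via macrocyclic borate 17 (not isolated)
Conditions: (R)-TRIP (10 mol %), toluene (1 mM; 16 added by syringe pump over 12 h), 0 °C → rt, then 40 °C, 6 h
Reagents that add atoms: none
Why: Proposed new method: a chiral phosphoric acid-catalysed intramolecular allylboration that closes the 14-membered ring — the acid hydrogen-bonds to a pinacol oxygen of the electron-poor allylboronate (inert without a catalyst at rt) and its P=O contacts the formyl C–H, so C1 adds to C2 through a chair in which the C14 chain (cis to CH2B) is axial and C3 equatorial, giving the syn (1S,2S) borate 17, whose alkoxide then displaces methoxide from the adjacent ester to form the cis α-methylene lactone; (R)-TRIP is expected to choose the same aldehyde face as in step 4 (2S here) and override the remote C13 centre; the closest known reactions are the intermolecular phosphoric acid-catalysed allylboration of aldehydes and the acid-promoted allylboration–lactonisation of 2-alkoxycarbonyl allylboronates, neither shown for a macrocyclisation.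

## Compound list

1 | nerylacetone, (5Z)-6,10-dimethylundeca-5,9-dien-2-one | CC(=O)CC/C=C(/C)CCC=C(C)C | starting material
2 | diethyl {2-[methoxy(methyl)amino]-2-oxoethyl}phosphonate | CCOP(=O)(CC(=O)N(C)OC)OCC | starting material
3 | (2E,6Z)-N-methoxy-N,3,7,11-tetramethyldodeca-2,6,10-trienamide | CON(C)C(=O)/C=C(\C)CC/C=C(/C)CCC=C(C)C | intermediate
4 | (2E,6Z,10E)-12-hydroxy-N-methoxy-N,3,7,11-tetramethyldodeca-2,6,10-trienamide (not isolated) | CON(C)C(=O)/C=C(\C)CC/C=C(/C)CC/C=C(\C)CO | intermediate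
5 | (2E,6Z,10E)-N-methoxy-N,3,7,11-tetramethyl-12-oxododeca-2,6,10-trienamide | CON(C)C(=O)/C=C(\C)CC/C=C(/C)CC/C=C(\C)C=O | intermediate
6 | (2E,6Z)-9-[(2S,3R)-3-formyl-3-methyloxiran-2-yl]-N-methoxy-N,3,7-trimethylnona-2,6-dienamide | CON(C)C(=O)/C=C(\C)CC/C=C(/C)CC[C@@H]1O[C@@]1(C)C=O | intermediate
7 | allylboronic acid pinacol ester, 2-allyl-4,4,5,5-tetramethyl-1,3,2-dioxaborolane | C=CCB1OC(C)(C)C(C)(C)O1 | starting material
8 | (2E,6Z)-N-methoxy-N,3,7-trimethyl-9-[(2S,3S)-3-methyl-3-[(1R)-1-[(4,4,5,5-tetramethyl-1,3,2-dioxaborolan-2-yl)oxy]but-3-en-1-yl]oxiran-2-yl]nona-2,6-dienamide (not isolated) | CON(C)C(=O)/C=C(\C)CC/C=C(/C)CC[C@@H]1O[C@@]1(C)[C@H](OB2OC(C)(C)C(C)(C)O2)CC=C | intermediate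
9 | (2E,6Z)-9-[(2S,3S)-3-[(1R)-1-hydroxybut-3-en-1-yl]-3-methyloxiran-2-yl]-N-methoxy-N,3,7-trimethylnona-2,6-dienamide | CON(C)C(=O)/C=C(\C)CC/C=C(/C)CC[C@@H]1O[C@@]1(C)[C@H](O)CC=C | intermediate
10 | aluminium hemiaminal of 9: the amide carbon carries H, N(OMe)Me and O–Al(iBu)2, and the carbinol oxygen carries Al(iBu)2 (not isolated) | CON(C)C(O[Al](CC(C)C)CC(C)C)/C=C(\C)CC/C=C(/C)CC[C@@H]1O[C@@]1(C)[C@H](O[Al](CC(C)C)CC(C)C)CC=C | intermediate
11 | (2E,6Z)-9-[(2S,3S)-3-[(1R)-1-hydroxybut-3-en-1-yl]-3-methyloxiran-2-yl]-3,7-dimethylnona-2,6-dienal | O=C/C=C(\C)CC/C=C(/C)CC[C@@H]1O[C@@]1(C)[C@H](O)CC=C | intermediate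
12 | (1R)-1-[(2R,3S)-3-[(3Z,7E)-3,7-dimethyl-9-oxonona-3,7-dien-1-yl]-2-methyloxiran-2-yl]but-3-en-1-yl acetate | O=C/C=C(\C)CC/C=C(/C)CC[C@@H]1O[C@@]1(C)[C@H](OC(C)=O)CC=C | intermediate
13 | methyl 2-(bromomethyl)acrylate | C=C(CBr)C(=O)OC | starting material
14 | bis(pinacolato)diboron | CC1(C)OB(OC1(C)C)B1OC(C)(C)C(C)(C)O1 | starting material
15 | methyl 2-[(4,4,5,5-tetramethyl-1,3,2-dioxaborolan-2-yl)methyl]prop-2-enoate | C=C(CB1OC(C)(C)C(C)(C)O1)C(=O)OC | intermediate
16 | methyl (2E,5R)-5-acetoxy-5-[(2R,3S)-3-[(3Z,7E)-3,7-dimethyl-9-oxonona-3,7-dien-1-yl]-2-methyloxiran-2-yl]-2-[(4,4,5,5-tetramethyl-1,3,2-dioxaborolan-2-yl)methyl]pent-2-enoate | O=C/C=C(\C)CC/C=C(/C)CC[C@@H]1O[C@@]1(C)[C@H](OC(C)=O)C/C=C(/C(=O)OC)CB1OC(C)(C)C(C)(C)O1 | intermediate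
17 | methyl 2-[(1S,2S,3E,7Z,11S,12R,13R)-13-acetoxy-11,12-epoxy-4,8,12-trimethyl-2-[(4,4,5,5-tetramethyl-1,3,2-dioxaborolan-2-yl)oxy]cyclotetradeca-3,7-dien-1-yl]prop-2-enoate (not isolated) | C=C(C(=O)OC)[C@H]1[C@@H](OB2OC(C)(C)C(C)(C)O2)/C=C(\C)CC/C=C(/C)CC[C@@H]3O[C@@]3(C)[C@H](OC(C)=O)C1 | intermediate
18 | (1S,2S,3E,7Z,11S,12R,13R)-13-acetoxy-11,12-epoxycembra-3,7,15(17)-trien-16,2-olide (cis-fused α-methylene-γ-lactone on a 14-membered ring) | C=C1C(=O)O[C@H]2/C=C(\C)CC/C=C(/C)CC[C@@H]3O[C@@]3(C)[C@H](OC(C)=O)C[C@@H]12 | target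

## Step count and risks

Total steps: 9 (eight on the main line plus one reagent-making step, step 7). Longest linear sequence: 8 steps (1–6, 8, 9).

The three steps most likely to fail are steps 9, 8 and 4.

Step 9 (the proposed ring closure). The risks are a phosphoric acid too weak to activate the ester-bearing boronate, the macrocycle or C13 overriding the catalyst to give the (1R,2R) cis isomer, and oligomerisation. The fallback uses known chemistry, sets out from 12 and comes back at 18. Cross-metathesis of 12 with methyl 2-(bromomethyl)acrylate 13 (same ruthenium catalyst, CH2Cl2, 40 °C) gives methyl (2Z,5R)-5-acetoxy-2-(bromomethyl)-5-[(2R,3S)-3-[(3Z,7E)-3,7-dimethyl-9-oxonona-3,7-dien-1-yl]-2-methyloxiran-2-yl]pent-2-enoate F5. An indium-mediated intramolecular Barbier allylation (In powder, THF/H2O, 2 mM, rt), the established way to close such rings from a 2-(bromomethyl)enoate and an aldehyde, then gives, through its ester-chelated cyclic transition state, the syn adduct methyl 2-[(1S,2S,3E,7Z,11S,12R,13R)-13-acetoxy-11,12-epoxy-2-hydroxy-4,8,12-trimethylcyclotetradeca-3,7-dien-1-yl]prop-2-enoate F6. F6 lactonises on standing or with catalytic pyridinium p-toluenesulfonate to 18.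

Step 8 (cross-metathesis with the boron-bearing acrylate). The risk is slow turnover of the hindered 1,1-disubstituted partner or interference of the boronate with the ruthenium carbene. The fallback separates C=C from C–B bond formation, sets out from 12 and comes back at 16. Methyl 2-(acetoxymethyl)acrylate F3 (from commercial methyl 2-(hydroxymethyl)acrylate, Ac2O, pyridine) is used as the metathesis partner to give methyl (2E,5R)-5-acetoxy-2-(acetoxymethyl)-5-[(2R,3S)-3-[(3Z,7E)-3,7-dimethyl-9-oxonona-3,7-dien-1-yl]-2-methyloxiran-2-yl]pent-2-enoate F4. Palladium-catalysed allylic borylation (Pd2(dba)3, zerovalent palladium, 2.5 mol %, with 14, DMSO, 50 °C) then ionises only the activated allylic acetate and delivers boron to the CH2 end of the π-allyl complex, giving 16. This fallback still relies on metathesis, so it does not help if the substrate itself is the problem.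

Step 4 (allylboration of the α-quaternary epoxy aldehyde). The risk is incomplete catalyst control (erythro epimer) or acid-induced epoxide opening. The fallback moves the stereo-determining event to a ketone reduction, sets out from 6 and comes back at 9. Barbier allylation with allyl bromide and In powder in THF/H2O gives both carbinol epimers, (2E,6Z)-9-[(2S,3S)-3-[(1RS)-1-hydroxybut-3-en-1-yl]-3-methyloxiran-2-yl]-N-methoxy-N,3,7-trimethylnona-2,6-dienamide F1. Dess–Martin oxidation (NaHCO3, CH2Cl2) gives (2E,6Z)-9-[(2S,3R)-3-(but-3-enoyl)-3-methyloxiran-2-yl]-N-methoxy-N,3,7-trimethylnona-2,6-dienamide F2. Corey–Bakshi–Shibata reduction ((S)-2-methyl-CBS-oxazaborolidine 20 mol %, catecholborane, toluene, −78 °C; large group = epoxide carbon, small group = allyl CH2) then returns the (R) carbinol 9.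

## Further compounds

F1 | step 4 | (2E,6Z)-9-[(2S,3S)-3-[(1RS)-1-hydroxybut-3-en-1-yl]-3-methyloxiran-2-yl]-N-methoxy-N,3,7-trimethylnona-2,6-dienamide (both carbinol epimers) | CON(C)C(=O)/C=C(\C)CC/C=C(/C)CC[C@@H]1O[C@@]1(C)C(O)CC=C
F2 | step 4 | (2E,6Z)-9-[(2S,3R)-3-(but-3-enoyl)-3-methyloxiran-2-yl]-N-methoxy-N,3,7-trimethylnona-2,6-dienamide | CON(C)C(=O)/C=C(\C)CC/C=C(/C)CC[C@@H]1O[C@@]1(C)C(=O)CC=C
F3 | step 8 | methyl 2-(acetoxymethyl)acrylate | C=C(COC(C)=O)C(=O)OC
F4 | step 8 | methyl (2E,5R)-5-acetoxy-2-(acetoxymethyl)-5-[(2R,3S)-3-[(3Z,7E)-3,7-dimethyl-9-oxonona-3,7-dien-1-yl]-2-methyloxiran-2-yl]pent-2-enoate | O=C/C=C(\C)CC/C=C(/C)CC[C@@H]1O[C@@]1(C)[C@H](OC(C)=O)C/C=C(/C(=O)OC)COC(C)=O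
F5 | step 9 | methyl (2Z,5R)-5-acetoxy-2-(bromomethyl)-5-[(2R,3S)-3-[(3Z,7E)-3,7-dimethyl-9-oxonona-3,7-dien-1-yl]-2-methyloxiran-2-yl]pent-2-enoate | O=C/C=C(\C)CC/C=C(/C)CC[C@@H]1O[C@@]1(C)[C@H](OC(C)=O)C/C=C(/C(=O)OC)CBr
F6 | step 9 | methyl 2-[(1S,2S,3E,7Z,11S,12R,13R)-13-acetoxy-11,12-epoxy-2-hydroxy-4,8,12-trimethylcyclotetradeca-3,7-dien-1-yl]prop-2-enoate | C=C(C(=O)OC)[C@H]1[C@@H](O)/C=C(\C)CC/C=C(/C)CC[C@@H]3O[C@@]3(C)[C@H](OC(C)=O)C1
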